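**Retrosynthetic overview**

1. Target 25 ⇐ chemoselective opening of the cis-fused α-methylene-γ-lactone 24 (C6–O/C12); the C8 ester ⇐ C8–OH + Roche-ester-derived acid 22; the exo-methylene ⇐ Eschenmoser methylenation.
2. Lactone ⇐ equatorial hydride reduction of the C6 ketone 13; its C7 acetate arm and C5 hydroxypropenyl unit ⇐ enolate alkylation and Pd-catalysed α-alkenylation.
3. Quaternary C10 ⇐ two successive conjugate additions (vinyl, then methyl) to (S)-5-silyloxycyclohexenone 6, both steered by the C8 silyloxy group.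
4. 6 ⇐ (S)-3-hydroxycyclohexanone 3 ⇐ key step: one-flask hydrogenative dearomatisation of resorcinol to the symmetric 1,3-dione and ketoreductase desymmetrisation, which sets C8, the only catalyst-controlled stereocentre.
5. Ring order: the carbocycle is the resorcinol ring throughout; the only other ring, the γ-lactone, is closed in step 9 and opened in step 16.

Assumption: the target is made exactly as drawn (free C12 acid, free axial C6 hydroxyl, i.e. the seco acid of the 6,12-lactone); ring carbons are called C5–C10 (elemane numbering: C10 quaternary, C9 CH2, C8 ester carbinol, C7 acrylic acid carbon, C6 carbinol, C5 hydroxypropenyl carbon).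

This route is a paper design and has not been run; the stereochemical outcomes rest on conformational arguments.

**Route**

Step 1
Reactants: 1 resorcinol
Product: 3 (S)-3-hydroxycyclohexan-1-one, via cyclohexane-1,3-dione 2 (not isolated)
Conditions: H2 (5 bar), Pd/C, NaOH (1.05 equiv), H2O, 50 °C; filter; HCl to pH 6.5; (S)-selective ketoreductase, NADP+ (cat.), i-PrOH (10 vol %), 30 °C
Reagents that add atoms: none
Why: Proposed new method: a one-flask dearomatisation–desymmetrisation in which hydrogenation of the resorcinolate stops at the enolate of the vinylogous acid 2 and an (S)-selective ketoreductase then delivers hydride to one face of one of the two homotopic carbonyls of the neutral diketone present at pH 6.5, setting C8 (S) as the only stereocentre fixed by a chiral catalyst; the closest known reaction types are the alkaline hydrogenation of resorcinol to dihydroresorcinol and the microbial or ketoreductase mono-reduction of cyclohexane-1,3-diones.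

Step 2
Reactants: 3 (S)-3-hydroxycyclohexan-1-one
Product: 4 (S)-3-[(tert-butyldimethylsilyl)oxy]cyclohexan-1-one
Conditions: t-BuMe2SiCl, imidazole, DMF, 0 → 25 °C
Reagents that add atoms: tert-butyldimethylsilyl chloride, CC(C)(C)[Si](C)(C)Cl
Why: Standard silylation of the β-hydroxy ketone under neutral conditions (no β-elimination) gives the bulky C8 ether that later steers both conjugate additions and the C7 alkylation, the stereocentre being untouched.

Step 3
Reactants: 4 (S)-3-[(tert-butyldimethylsilyl)oxy]cyclohexan-1-one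
Product: 6 (S)-5-[(tert-butyldimethylsilyl)oxy]cyclohex-2-en-1-one, via silyl enol ether 5 (not isolated)
Conditions: LiN(i-Pr)2, Me3SiCl, THF, −78 °C; then Pd(OAc)2 (10 mol %), O2 (1 atm), DMSO, 25 °C
Reagents that add atoms: none
Why: Kinetic enolisation takes place at C5, away from the β-silyloxy group, and Saegusa–Ito dehydrogenation of silyl enol ether 5 (catalytic divalent palladium reoxidised by O2) gives the C5=C10 enone while C8 stays as set.

Step 4
Reactants: 6 (S)-5-[(tert-butyldimethylsilyl)oxy]cyclohex-2-en-1-one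
Product: 8 (S)-5-[(tert-butyldimethylsilyl)oxy]-3-ethenylcyclohex-2-en-1-one, via vinyl silyl enol ether 7 (not isolated)
Conditions: CH2=CHMgBr, CuBr·SMe2 (10 mol %), Me3SiCl, THF, −78 °C; then Pd(OAc)2 (10 mol %), O2 (1 atm), DMSO, 25 °C
Reagents that add atoms: vinylmagnesium bromide, C=C[Mg]Br
Why: Copper-catalysed conjugate addition of the vinyl Grignard reagent with in situ silylation puts the vinyl group on C10 (anti to the C8 silyloxy group, a centre that is erased again) and a second Saegusa–Ito oxidation regenerates the enone as the cross-conjugated dienone, so that the quaternary centre can be completed by the next nucleophile.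

Step 5
Reactants: 8 (S)-5-[(tert-butyldimethylsilyl)oxy]-3-ethenylcyclohex-2-en-1-one
Product: 9 tert-butyl{[(1S,5S)-5-ethenyl-5-methyl-3-(trimethylsilyloxy)cyclohex-3-en-1-yl]oxy}dimethylsilane
Conditions: MeMgBr, Cu(OTf)2 (5 mol %), SIMes·HCl (6 mol %), Et2O, −30 °C; then Me3SiCl, Et3N, −30 → 0 °C
Reagents that add atoms: methylmagnesium bromide, C[Mg]Br; chlorotrimethylsilane, C[Si](C)(C)Cl
Why: NHC–copper-catalysed conjugate addition of Grignard reagents is 1,4-selective on 3-alkenyl cyclohexenones, and axial attack anti to the pseudo-equatorial C8 silyloxy group places the new methyl trans and the vinyl cis to C8–O, which sets the quaternary C10 (S), while silylation stores the regiodefined C5 enolate as enol ether 9.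

Step 6
Reactants: 10 2-bromoprop-2-en-1-ol
Product: 11 [(2-bromoprop-2-en-1-yl)oxy](tert-butyl)diphenylsilane
Conditions: t-BuPh2SiCl, imidazole, CH2Cl2, 25 °C
Reagents that add atoms: tert-butyl(chloro)diphenylsilane, CC(C)(C)[Si](Cl)(c1ccccc1)c1ccccc1
Why: Routine silylation of the primary allylic alcohol gives an acid-stable ether that can later be kept while the C8 silyl ether is removed, no stereocentre being involved.

Step 7
Reactants: 9 tert-butyl{[(1S,5S)-5-ethenyl-5-methyl-3-(trimethylsilyloxy)cyclohex-3-en-1-yl]oxy}dimethylsilane; 11 [(2-bromoprop-2-en-1-yl)oxy](tert-butyl)diphenylsilane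
Product: 12 (2R,3S,5S)-5-[(tert-butyldimethylsilyl)oxy]-2-{3-[(tert-butyldiphenylsilyl)oxy]prop-1-en-2-yl}-3-ethenyl-3-methylcyclohexan-1-one
Conditions: MeLi, THF, 0 °C; ZnCl2; Pd2(dba)3 (3 mol %), P(t-Bu)3 (6 mol %), 11, 50 °C; then LiN(SiMe3)2, −78 °C; AcOH, −78 °C
Reagents that add atoms: none
Why: Methyllithium releases the regiodefined enolate and palladium-catalysed α-alkenylation of its zinc enolate with the vinyl bromide (Negishi-type ketone α-vinylation through zerovalent palladium) forms the C5–C4 bond, after which the product is converted into its extended enolate and protonated kinetically at C5 from the face opposite the axial C10 methyl, so the side chain ends equatorial and cis to that methyl (5R), which is also the more stable epimer.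

Step 8
Reactants: 12 (2R,3S,5S)-5-[(tert-butyldimethylsilyl)oxy]-2-{3-[(tert-butyldiphenylsilyl)oxy]prop-1-en-2-yl}-3-ethenyl-3-methylcyclohexan-1-one
Product: 13 methyl 2-[(1R,2S,4S,5R)-2-[(tert-butyldimethylsilyl)oxy]-5-{3-[(tert-butyldiphenylsilyl)oxy]prop-1-en-2-yl}-4-ethenyl-4-methyl-6-oxocyclohexyl]acetate
Conditions: LiN(i-Pr)2, THF, −78 °C; BrCH2CO2Me, DMPU, −78 → −40 °C
Reagents that add atoms: methyl bromoacetate, COC(=O)CBr
Why: Kinetic deprotonation takes the open C7 methylene and not the C5 methine, which is buried between the quaternary C10 and the branched alkene, and the enolate is alkylated (SN2) anti to the neighbouring C8 silyloxy group, so the acetate arm ends equatorial, trans to C8–O and cis to the C5 chain (7R), the cold conditions suppressing β-elimination of the silyloxy group.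

Step 9
Reactants: 13 methyl 2-[(1R,2S,4S,5R)-2-[(tert-butyldimethylsilyl)oxy]-5-{3-[(tert-butyldiphenylsilyl)oxy]prop-1-en-2-yl}-4-ethenyl-4-methyl-6-oxocyclohexyl]acetate
Product: 15 (3aS,4S,6S,7R,7aS)-4-[(tert-butyldimethylsilyl)oxy]-7-{3-[(tert-butyldiphenylsilyl)oxy]prop-1-en-2-yl}-6-ethenyl-6-methylhexahydro-1-benzofuran-2(3H)-one, via hydroxy ester 14 (not isolated)
Conditions: LiBH(s-Bu)3, THF, −78 → 0 °C
Reagents that add atoms: none
Why: The bulky borohydride attacks the C6 ketone from the equatorial side because the axial face is blocked by the 1,3-related axial C10 methyl and by both equatorial α-substituents, so the alkoxide is axial and cis to both neighbours (6S) and lactonises at once with the cis acetate arm to the cis-fused γ-lactone (diastereoselective ketone reduction followed by transesterification).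

Step 10
Reactants: 15 (3aS,4S,6S,7R,7aS)-4-[(tert-butyldimethylsilyl)oxy]-7-{3-[(tert-butyldiphenylsilyl)oxy]prop-1-en-2-yl}-6-ethenyl-6-methylhexahydro-1-benzofuran-2(3H)-one
Product: 18 (3aS,4S,6S,7R,7aS)-4-[(tert-butyldimethylsilyl)oxy]-7-{3-[(tert-butyldiphenylsilyl)oxy]prop-1-en-2-yl}-6-ethenyl-6-methyl-3-methylidenehexahydro-1-benzofuran-2(3H)-one, via Mannich base 16 (not isolated), via methiodide 17 (not isolated)
Conditions: LiN(i-Pr)2, THF, −78 °C; [CH2=NMe2]I, −78 → 25 °C; MeI, MeOH, 25 °C; NaHCO3 (aq), CH2Cl2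
Reagents that add atoms: N,N-dimethylmethyleneiminium iodide (Eschenmoser's salt), C=[N+](C)C.[I-]
Why: Eschenmoser methylenation, that is Mannich reaction of the lactone enolate with the iminium salt, N-methylation and base-induced elimination of trimethylamine, installs the C11=C13 exo-methylene without touching a stereocentre.

Step 11
Reactants: 18 (3aS,4S,6S,7R,7aS)-4-[(tert-butyldimethylsilyl)oxy]-7-{3-[(tert-butyldiphenylsilyl)oxy]prop-1-en-2-yl}-6-ethenyl-6-methyl-3-methylidenehexahydro-1-benzofuran-2(3H)-one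
Product: 19 (3aR,4S,6S,7R,7aS)-7-{3-[(tert-butyldiphenylsilyl)oxy]prop-1-en-2-yl}-6-ethenyl-4-hydroxy-6-methyl-3-methylidenehexahydro-1-benzofuran-2(3H)-one
Conditions: camphorsulfonic acid (20 mol %), MeOH–CH2Cl2 1:1, 0 → 25 °C
Reagents that add atoms: none
Why: Acid-catalysed methanolysis cleaves the dimethyl-tert-butylsilyl ether far faster than the diphenyl-tert-butylsilyl ether, so only the C8 hydroxyl is released and no stereocentre is affected.

Step 12
Reactants: 20 methyl (R)-3-hydroxy-2-methylpropanoate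
Product: 21 methyl (R)-3-[(tert-butyldimethylsilyl)oxy]-2-methylpropanoate
Conditions: t-BuMe2SiCl, imidazole, CH2Cl2, 0 → 25 °C
Reagents that add atoms: tert-butyldimethylsilyl chloride, CC(C)(C)[Si](C)(C)Cl
Why: Silylation of the primary alcohol of the Roche ester protects it for the later esterification, the (R) centre not being involved.

Step 13
Reactants: 21 methyl (R)-3-[(tert-butyldimethylsilyl)oxy]-2-methylpropanoate
Product: 22 (R)-3-[(tert-butyldimethylsilyl)oxy]-2-methylpropanoic acid
Conditions: LiOH, THF–H2O, 0 → 25 °C; then 1 M HCl to pH 3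
Reagents that add atoms: lithium hydroxide, [Li+].[OH-]
Why: Mild saponification of the methyl ester gives the acid without epimerising the α-stereocentre.

Step 14
Reactants: 19 (3aR,4S,6S,7R,7aS)-7-{3-[(tert-butyldiphenylsilyl)oxy]prop-1-en-2-yl}-6-ethenyl-4-hydroxy-6-methyl-3-methylidenehexahydro-1-benzofuran-2(3H)-one; 22 (R)-3-[(tert-butyldimethylsilyl)oxy]-2-methylpropanoic acid
Product: 23 (3aR,4S,6S,7R,7aS)-7-{3-[(tert-butyldiphenylsilyl)oxy]prop-1-en-2-yl}-6-ethenyl-6-methyl-3-methylidene-2-oxooctahydro-1-benzofuran-4-yl (R)-3-[(tert-butyldimethylsilyl)oxy]-2-methylpropanoate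
Conditions: DCC, DMAP (20 mol %), CH2Cl2, 0 → 25 °C
Reagents that add atoms: none
Why: Steglich esterification (carbodiimide activation with acyl transfer through the acylpyridinium) acylates the only free hydroxyl, the equatorial C8–OH, with retention at C8 and without loss of the (R) configuration of the acid.

Step 15
Reactants: 23 (3aR,4S,6S,7R,7aS)-7-{3-[(tert-butyldiphenylsilyl)oxy]prop-1-en-2-yl}-6-ethenyl-6-methyl-3-methylidene-2-oxooctahydro-1-benzofuran-4-yl (R)-3-[(tert-butyldimethylsilyl)oxy]-2-methylpropanoate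
Product: 24 (3aR,4S,6S,7R,7aS)-6-ethenyl-7-(3-hydroxyprop-1-en-2-yl)-6-methyl-3-methylidene-2-oxooctahydro-1-benzofuran-4-yl (R)-3-hydroxy-2-methylpropanoate
Conditions: HF·pyridine, pyridine, THF, 0 → 25 °C
Reagents that add atoms: none
Why: Buffered fluoride cleavage removes both primary silyl ethers while the α-methylene lactone and the C8 ester survive, no stereocentre being affected.

Step 16
Reactants: 24 (3aR,4S,6S,7R,7aS)-6-ethenyl-7-(3-hydroxyprop-1-en-2-yl)-6-methyl-3-methylidene-2-oxooctahydro-1-benzofuran-4-yl (R)-3-hydroxy-2-methylpropanoate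
Product: 25 2-[(1S,2S,3R,4S,6S)-4-ethenyl-2-hydroxy-3-(3-hydroxyprop-1-en-2-yl)-6-{[(2R)-3-hydroxy-2-methylpropanoyl]oxy}-4-methylcyclohexyl]prop-2-enoic acid
Conditions: LiOH (1.1 equiv), THF–H2O 3:1, 0 °C; then 0.5 M HCl to pH 5, 0 °C
Reagents that add atoms: lithium hydroxide, [Li+].[OH-]
Why: The strained and conjugatively activated α-methylene-γ-lactone is saponified much faster than the hindered α-branched secondary ester, and cold acidification to pH 5 liberates the seco acid with its axial C6 hydroxyl before relactonisation can occur, no stereocentre being affected.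

**Compound list**

1 | resorcinol (benzene-1,3-diol) | Oc1cccc(O)c1 | starting material
2 | cyclohexane-1,3-dione | O=C1CCCC(=O)C1 | intermediate
3 | (S)-3-hydroxycyclohexan-1-one | O=C1CCC[C@H](O)C1 | intermediate
4 | (S)-3-[(tert-butyldimethylsilyl)oxy]cyclohexan-1-one | O=C1CCC[C@H](O[Si](C)(C)C(C)(C)C)C1 | intermediate
5 | (S)-tert-butyldimethyl{[3-(trimethylsilyloxy)cyclohex-3-en-1-yl]oxy}silane (C5–C6 silyl enol ether of 4) | C[Si](C)(C)OC1=CCC[C@H](O[Si](C)(C)C(C)(C)C)C1 | intermediate
6 | (S)-5-[(tert-butyldimethylsilyl)oxy]cyclohex-2-en-1-one | O=C1C=CC[C@H](O[Si](C)(C)C(C)(C)C)C1 | intermediate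
7 | trimethylsilyl enol ether of trans-5-[(tert-butyldimethylsilyl)oxy]-3-ethenylcyclohexanone (vinyl trans to the silyloxy group) | C[Si](C)(C)OC1=C[C@@H](C=C)C[C@H](O[Si](C)(C)C(C)(C)C)C1 | intermediate
8 | (S)-5-[(tert-butyldimethylsilyl)oxy]-3-ethenylcyclohex-2-en-1-one | O=C1C=C(C=C)C[C@H](O[Si](C)(C)C(C)(C)C)C1 | intermediate
9 | tert-butyl{[(1S,5S)-5-ethenyl-5-methyl-3-(trimethylsilyloxy)cyclohex-3-en-1-yl]oxy}dimethylsilane (methyl trans, vinyl cis to the silyloxy group) | C=C[C@]1(C)C[C@H](O[Si](C)(C)C(C)(C)C)CC(O[Si](C)(C)C)=C1 | intermediate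
10 | 2-bromoprop-2-en-1-ol | C=C(Br)CO | starting material
11 | [(2-bromoprop-2-en-1-yl)oxy](tert-butyl)diphenylsilane | C=C(Br)CO[Si](c1ccccc1)(c1ccccc1)C(C)(C)C | intermediate
12 | (2R,3S,5S)-5-[(tert-butyldimethylsilyl)oxy]-2-{3-[(tert-butyldiphenylsilyl)oxy]prop-1-en-2-yl}-3-ethenyl-3-methylcyclohexan-1-one (C5 chain cis to C10 methyl) | C=C[C@]1(C)C[C@H](O[Si](C)(C)C(C)(C)C)CC(=O)[C@H]1C(=C)CO[Si](c2ccccc2)(c2ccccc2)C(C)(C)C | intermediate
13 | methyl 2-[(1R,2S,4S,5R)-2-[(tert-butyldimethylsilyl)oxy]-5-{3-[(tert-butyldiphenylsilyl)oxy]prop-1-en-2-yl}-4-ethenyl-4-methyl-6-oxocyclohexyl]acetate (C7 arm trans to C8–O, cis to the C5 chain) | C=C[C@]1(C)C[C@H](O[Si](C)(C)C(C)(C)C)[C@@H](CC(=O)OC)C(=O)[C@H]1C(=C)CO[Si](c2ccccc2)(c2ccccc2)C(C)(C)C | intermediate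
14 | C6 axial alcohol of 13 (hydroxy ester; 6-OH cis to both flanking chains) | C=C[C@]1(C)C[C@H](O[Si](C)(C)C(C)(C)C)[C@@H](CC(=O)OC)[C@@H](O)[C@H]1C(=C)CO[Si](c2ccccc2)(c2ccccc2)C(C)(C)C | intermediate
15 | (3aS,4S,6S,7R,7aS)-4-[(tert-butyldimethylsilyl)oxy]-7-{3-[(tert-butyldiphenylsilyl)oxy]prop-1-en-2-yl}-6-ethenyl-6-methylhexahydro-1-benzofuran-2(3H)-one (cis-fused C6–O/C12 lactone) | C=C[C@]1(C)C[C@H](O[Si](C)(C)C(C)(C)C)[C@@H](CC(=O)O2)[C@@H]2[C@H]1C(=C)CO[Si](c3ccccc3)(c3ccccc3)C(C)(C)C | intermediate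
16 | 3-[(dimethylamino)methyl] derivative of 15 (Mannich base; C11 epimers) | C=C[C@]1(C)C[C@H](O[Si](C)(C)C(C)(C)C)[C@@H](C(CN(C)C)C(=O)O2)[C@@H]2[C@H]1C(=C)CO[Si](c3ccccc3)(c3ccccc3)C(C)(C)C | intermediate
17 | trimethylammonium iodide of 16 (methiodide) | C=C[C@]1(C)C[C@H](O[Si](C)(C)C(C)(C)C)[C@@H](C(C[N+](C)(C)C)C(=O)O2)[C@@H]2[C@H]1C(=C)CO[Si](c3ccccc3)(c3ccccc3)C(C)(C)C.[I-] | intermediate
18 | (3aS,4S,6S,7R,7aS)-4-[(tert-butyldimethylsilyl)oxy]-7-{3-[(tert-butyldiphenylsilyl)oxy]prop-1-en-2-yl}-6-ethenyl-6-methyl-3-methylidenehexahydro-1-benzofuran-2(3H)-one | C=C[C@]1(C)C[C@H](O[Si](C)(C)C(C)(C)C)[C@@H](C(=C)C(=O)O2)[C@@H]2[C@H]1C(=C)CO[Si](c3ccccc3)(c3ccccc3)C(C)(C)C | intermediate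
19 | (3aR,4S,6S,7R,7aS)-7-{3-[(tert-butyldiphenylsilyl)oxy]prop-1-en-2-yl}-6-ethenyl-4-hydroxy-6-methyl-3-methylidenehexahydro-1-benzofuran-2(3H)-one | C=C[C@]1(C)C[C@H](O)[C@@H](C(=C)C(=O)O2)[C@@H]2[C@H]1C(=C)CO[Si](c3ccccc3)(c3ccccc3)C(C)(C)C | intermediate
20 | methyl (R)-3-hydroxy-2-methylpropanoate ((R)-Roche ester) | COC(=O)[C@H](C)CO | starting material
21 | methyl (R)-3-[(tert-butyldimethylsilyl)oxy]-2-methylpropanoate | COC(=O)[C@H](C)CO[Si](C)(C)C(C)(C)C | intermediate
22 | (R)-3-[(tert-butyldimethylsilyl)oxy]-2-methylpropanoic acid | OC(=O)[C@H](C)CO[Si](C)(C)C(C)(C)C | intermediate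
23 | (3aR,4S,6S,7R,7aS)-7-{3-[(tert-butyldiphenylsilyl)oxy]prop-1-en-2-yl}-6-ethenyl-6-methyl-3-methylidene-2-oxooctahydro-1-benzofuran-4-yl (R)-3-[(tert-butyldimethylsilyl)oxy]-2-methylpropanoate | C=C[C@]1(C)C[C@H](OC(=O)[C@H](C)CO[Si](C)(C)C(C)(C)C)[C@@H](C(=C)C(=O)O2)[C@@H]2[C@H]1C(=C)CO[Si](c3ccccc3)(c3ccccc3)C(C)(C)C | intermediate
24 | (3aR,4S,6S,7R,7aS)-6-ethenyl-7-(3-hydroxyprop-1-en-2-yl)-6-methyl-3-methylidene-2-oxooctahydro-1-benzofuran-4-yl (R)-3-hydroxy-2-methylpropanoate | C=C[C@]1(C)C[C@H](OC(=O)[C@H](C)CO)[C@@H](C(=C)C(=O)O2)[C@@H]2[C@H]1C(=C)CO | intermediate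
25 | 2-[(1S,2S,3R,4S,6S)-4-ethenyl-2-hydroxy-3-(3-hydroxyprop-1-en-2-yl)-6-{[(2R)-3-hydroxy-2-methylpropanoyl]oxy}-4-methylcyclohexyl]prop-2-enoic acid (CNP0462645.4) | C=C[C@]1(C)C[C@H](OC(=O)[C@H](C)CO)[C@@H](C(=C)C(=O)O)[C@@H](O)[C@H]1C(=C)CO | target

**Step count and weak points**

Total step count: 16. Longest linear sequence: 13 steps (steps 1–5, 7–11, 14–16); steps 6 and 12–13 make the two side fragments.

Three steps most likely to fail:

Step 7 (cross-coupling of a zinc enolate next to the quaternary carbon; the coupling may stall or the enolate may equilibrate). Fallback: set out from 9 and build the side chain by carbonyl addition instead of cross-coupling. The lithium enolate released from 9 with MeLi adds to acetone at −78 °C to give the acetone aldol F1 (kinetic C5 epimer). Burgess dehydration, then LiN(SiMe3)2 and AcOH at −78 °C (extended enolate, kinetic protonation at C5 as in step 7), gives the isopropenyl ketone F2. SeO2 (cat.)/t-BuOOH allylic hydroxylation of the isopropenyl methyl gives the allylic alcohol F3, and t-BuPh2SiCl/imidazole returns to 12.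

Step 8 (kinetic C7 enolate beside a β-silyloxy group and in the presence of the acidic C5–H; risks are wrong regiochemistry and β-elimination). Fallback: set out from 12 and use a Stork enamine in place of the lithium enolate. Pyrrolidine (TsOH cat., benzene, water removal) condenses toward the less hindered C7 to give the C6–C7 pyrrolidine enamine F4. This is C-alkylated with methyl bromoacetate (MeCN, 60 °C) and hydrolysed (aq AcOH/NaOAc), returning to 13 with the arm equatorial.

Step 16 (lactone opening in the presence of the C8 ester; risks are ester cleavage and relactonisation on acidification). Fallback: set out from 18, open the lactone before the side-chain ester exists and carry the acid as an allyl ester. LiOH, then allyl bromide/Cs2CO3 (DMF), gives the allyl ester hydroxy acrylate F5. HF·pyridine/pyridine removes the C8 silyl ether to give the diol F6. DCC/DMAP with 22 acylates the equatorial C8–OH selectively (the axial C6–OH between two branched carbons is inert) to give the diester F7. HF·pyridine removes both remaining silyl ethers to give the allyl ester triol F8, and Pd(PPh3)4/morpholine removes the allyl group under neutral conditions, coming back to the route at 25.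

**Further compounds**

F1 | step 7 | acetone aldol of the C5 enolate of 9 (kinetic C5 epimer; side chain trans to the C10 methyl) | C=C[C@]1(C)C[C@H](O[Si](C)(C)C(C)(C)C)CC(=O)[C@@H]1C(C)(C)O
F2 | step 7 | isopropenyl ketone (C5 configured as in 12) | C=C[C@]1(C)C[C@H](O[Si](C)(C)C(C)(C)C)CC(=O)[C@H]1C(C)=C
F3 | step 7 | allylic alcohol (12 without the tert-butyldiphenylsilyl group) | C=C[C@]1(C)C[C@H](O[Si](C)(C)C(C)(C)C)CC(=O)[C@H]1C(=C)CO
F4 | step 8 | C6–C7 pyrrolidine enamine of 12 | C=C[C@]1(C)C[C@H](O[Si](C)(C)C(C)(C)C)C=C(N2CCCC2)[C@H]1C(=C)CO[Si](c3ccccc3)(c3ccccc3)C(C)(C)C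
F5 | step 16 | allyl ester hydroxy acrylate (free C6–OH; C8 silyl ether and side-chain silyl ether retained) | C=C[C@]1(C)C[C@H](O[Si](C)(C)C(C)(C)C)[C@@H](C(=C)C(=O)OCC=C)[C@@H](O)[C@H]1C(=C)CO[Si](c2ccccc2)(c2ccccc2)C(C)(C)C
F6 | step 16 | C6,C8-diol allyl ester | C=C[C@]1(C)C[C@H](O)[C@@H](C(=C)C(=O)OCC=C)[C@@H](O)[C@H]1C(=C)CO[Si](c2ccccc2)(c2ccccc2)C(C)(C)C
F7 | step 16 | C8 (R)-3-silyloxy-2-methylpropanoate of F6 (diester) | C=C[C@]1(C)C[C@H](OC(=O)[C@H](C)CO[Si](C)(C)C(C)(C)C)[C@@H](C(=C)C(=O)OCC=C)[C@@H](O)[C@H]1C(=C)CO[Si](c2ccccc2)(c2ccccc2)C(C)(C)C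
F8 | step 16 | allyl ester of target 25 | C=C[C@]1(C)C[C@H](OC(=O)[C@H](C)CO)[C@@H](C(=C)C(=O)OCC=C)[C@@H](O)[C@H]1C(=C)CO
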